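**Conventions and assumption.** Each naphthalene unit is numbered as a 1-naphthol (hydroxyl on C1, methoxy on C8), and the target is A(C2)–(C4)B(C2)–(C4)C. Assumption: the two biaryl axes rotate freely at ambient temperature (the SMILES carries no axial descriptor), so the target is treated as achiral. Every sp3 centre made on the way is carried as a racemate or a diastereomer mixture.

## The problem

The target 19 is a linear trimer of 8-methoxy-1-naphthol. Unit A is bonded through C2 to C4 of unit B, and unit B through C2 to C4 of unit C, so both biaryl bonds are ortho–para links between electron-rich naphthol rings. Every substituent sits on a phenol ring (C2 or C4) and none on an anisole ring, so the central question is regiochemistry: ortho or para to the hydroxyl, and phenol ring or anisole ring. There is no stereocentre to set. Any sp3 centre created en route can control nothing, needs no control, and must be erasable. The three free peri-methoxy naphthols are easily oxidized and are carbon nucleophiles at their open positions (A4, C2), so the hydroxyls stay masked until the last operation, and that operation must avoid oxidants and free electrophiles. The feature that permits the key step lies in unit C: C2 and C3 are unsubstituted CH groups between the oxygenated C1 and the arylated C4, and C1 and C4 hang on the adjacent carbons C8a and C4a of the anisole ring. A C2=C3 alkene between two carbinol carbons held ortho on an anisole therefore encodes the whole phenol ring of unit C. Because C4 would be tertiary and doubly benzylic while C1 is secondary, dehydration can only remove the C4 oxygen, which leaves the surviving oxygen on C1, peri to the methoxy group.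

## Retrosynthesis

**Target 19 back to dihydronaphthalenol 17.** The three hydroxyls of 19 are masked as MOM ethers in 18. Unit C of 18 is then taken back to the 1,4-dihydronaphthalene 17 by adding the elements of a hydroxyl at C4 and a hydrogen at C1. The C1 oxygen is carried as a MOM ether, not as a free hydroxyl. After aromatization it becomes the third aryl MOM ether, so one acid treatment finishes the synthesis and no separate protecting group has to be removed beforehand. The forward reaction must ionize only the tertiary C4 carbinol and must not let a nucleophilic solvent enter at C1 or C2 before the ring is aromatic.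

**17 back to diene 16.** The C2=C3 bond is cut by ring-closing metathesis. Against cuts at C1–C8a/C4–C4a (aryne cycloaddition) or C1–C2 (anionic acylation), this cut involves no regiochemical or periselectivity question, since the positions of both oxygens are fixed by the carbon skeleton of 16. The precursor 16 is acyclic at unit C and carries two monosubstituted alkenes held ortho on an arene, the best case for a six-membered closure.

**16 back to aldehyde 9 and aryl bromide 12.** The C4–C3 bond is cut by a vinyl addition to diaryl ketone 15. Ketone 15 comes from carbinol 14, and the C4–C4a bond of 14 from the aryllithium 13 (made from bromide 12) and aldehyde 9. The B2–C4 bond is thus already present in 9 as the formyl carbon. The neighbouring cut, a direct biaryl coupling at B2–C4 with a second equivalent of bromide 6, would be shorter. The ring synthesis is preferred here because the terminal unit then grows from a simple benzaldehyde, so the terminal naphthol can be varied without a new regioselective halogenation each time. The direct coupling is kept as the fallback for the key step.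

**12 back to aldehyde 10.** The C1–C2 bond is cut by a vinyl addition to 2-bromo-6-methoxybenzaldehyde 10, giving allylic alcohol 11, which is protected as MOM ether 12. The 1,2,3-substitution pattern of 10 (methoxy, formyl, bromine) is exactly C8, C8a–C1 and C4a of unit C, so no regiochemistry has to be created on this ring.

**9 back to biaryl 7.** The formyl group is removed from B2. In 7 the MOM-oxy group of unit B has exactly one ortho hydrogen (B2), whereas that of unit A has none, so directed lithiation through 8 should place the carbonyl carbon where it is needed.

**7 back to boronate 4 and bromide 6.** The A2–B4 bond is cut by a Suzuki coupling. An oxidative phenol coupling would give ortho–ortho, ortho–para and para–para dimers together. The cross-coupling assigns ortho to one partner and para to the other.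

**4 and 6 back to naphthol 1.** Boronate 4 arises from MOM ether 2 by ortho-lithiation (via 3) and borylation. Bromide 6 arises from 1 by para-bromination to 5 and MOM protection. Bromination is done on the free naphthol, because in the ether 2 the positions para to the MOM-oxy and para to the methoxy group would compete. One purchased naphthol supplies units A and B.

## Roads not taken

**Alternative 1:** The cut is at A8–A8a and A5–A4a, so the anisole ring of unit A is built last. In the forward step fluoride induces 1,2-elimination of the ortho-silylaryl triflate A2, which holds the phenol ring of unit A and the complete B–C portion. The resulting aryne adds across C3 and C6 of 3-methoxy-2-pyrone A3, and cycloreversion expels the lactone bridge to give A1, the tris-MOM ether of the target (identical with 18).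
- Merits: the step ends directly at the fully aromatic, protected trimer, passes through no acid-labile carbinol, and fluoride is harmless to MOM ethers.
- Weak points: A2 is a pentasubstituted benzene (silyl, triflate, MOM-oxy and a large biaryl substituent) whose preparation presupposes both biaryl bonds. The orientation of the cycloaddition rests only on the polarization of a 3-alkoxy aryne and must place the methoxy group peri to the MOM-oxy group, the more crowded arrangement, so the 5-methoxy isomer is a likely companion. 2-Pyrones are sluggish dienes toward short-lived arynes.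
- Comparison: this road builds by cycloaddition a ring that can be bought intact in naphthol 1. It is better in that nothing after the key step is acid-sensitive. The chosen plan sets against this that its sensitive carbinols 16 and 17 live for two steps only, that their collapse is the desired reaction, and that its ring closure has no regiochemical question.

**Alternative 2:** The cut is at A1–A2. In the forward step LiN(iPr)2 removes a proton from the doubly activated CH2 of the ortho-allylbenzamide A5. The 1,3-diarylallyl anion attacks the diethylamide carbonyl through the terminus that bears unit B, the amide nitrogen leaves, and tautomerization gives A4, the trimer with the unit A hydroxyl free and units B and C as MOM ethers.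
- Merits: the amide carbon becomes C1 next to the methoxy group, so regiochemistry is fixed by construction. The naphthol appears at the correct oxidation level, no transition metal is needed, and MOM ethers tolerate the base.
- Weak points: A5 must already contain the B–C biaryl, so the B2–C4 bond still needs a coupling or a ring synthesis of its own. A5 also needs an alkenyl handle at B4 and an ortho-allylation of a 2-methoxybenzamide. The attacking carbon is flanked by the peri hydrogen of unit B and the amide by two ortho substituents, so the closure is congested. The lithium amide can also metalate next to the MOM-oxy groups.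
- Comparison: the two plans are equal in regiochemical certainty, and this road is better in avoiding acid-sensitive intermediates. It is not shorter, because it leaves the second biaryl bond unsolved, whereas the chosen plan makes B2–C4 by formylation and carbonyl addition and buys units A and B as naphthalenes.

**Alternative 3:** The cut is at C4–C4a and C1–C8a, the same ring as in the chosen plan. In the forward step n-BuLi at low temperature converts the iodo triflate A7 into the methoxy-substituted aryne. This adds across C1 and C4 of the bis(trimethylsilyl) vinylketene acetal A8, which carries the A–B half on its terminal carbon. Loss of silanol on work-up aromatizes the adduct to A6, the trimer with the unit C hydroxyl free and units A and B as MOM ethers.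
- Merits: this is the most convergent of the four plans. One step makes both bonds to the anisole ring at the naphthol oxidation level. The methoxy group of the aryne directs the nucleophilic diene terminus to the carbon meta to it, which puts the oxygenated carbon peri to the methoxy group as required. Counted from aldehyde 9 it would be shorter than the chosen sequence by a few steps.
- Weak points: ketene silyl acetals tend to add to arynes in the (2+2) mode across the oxygenated double bond, giving benzocyclobutenone ketals instead of the (4+2) adduct. The diene must reach an s-cis conformation with a terminus crowded by an ortho-MOM-oxy naphthyl group. A8 is hydrolytically fragile and has to survive the alkyllithium.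
- Comparison: in step count this road is better. The chosen plan sets against it that every carbon–carbon bond is made by a polar addition or a metathesis with no periselectivity issue, that the ring type is an established product of ring-closing metathesis, and that the fate of the two oxygens is decided by substitution (tertiary against secondary carbinol), not by the orientation of a cycloaddition.

Key step: step 12

## Route

Step 1
Reactants: 1 8-methoxynaphthalen-1-ol
Product: 2 1-methoxy-8-(methoxymethoxy)naphthalene
Conditions: NaH, MOMCl, DMF, 0 °C → rt
Reagents that add atoms: chloromethyl methyl ether (MOMCl), COCCl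
Why: O-Alkylation of the sodium naphtholate (MOM protection); NaH breaks the peri hydrogen bond to the methoxy group and the hydroxyl is the only acidic site.

Step 2
Reactants: 2 1-methoxy-8-(methoxymethoxy)naphthalene
Product: 4 2-[8-methoxy-1-(methoxymethoxy)naphthalen-2-yl]-4,4,5,5-tetramethyl-1,3,2-dioxaborolane, via 2-lithio-8-methoxy-1-(methoxymethoxy)naphthalene 3 (not isolated)
Conditions: n-BuLi, TMEDA, THF, 0 °C; iPrOBpin, −78 °C → rt; H2O
Reagents that add atoms: 2-isopropoxy-4,4,5,5-tetramethyl-1,3,2-dioxaborolane (iPrOBpin), CC(C)OB1OC(C)(C)C(C)(C)O1
Why: Directed ortho-metalation followed by electrophilic borylation; the MOM-oxy group is a stronger director than the methoxy group and C2 is its only ortho position, so lithiation should give 3, which the borate ester converts into the pinacol boronate.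

Step 3
Reactants: 1 8-methoxynaphthalen-1-ol
Product: 5 4-bromo-8-methoxynaphthalen-1-ol
Conditions: NBS (1.0 equiv), MeCN, −20 → 0 °C
Reagents that add atoms: N-bromosuccinimide (NBS), O=C1CCC(=O)N1Br
Why: Electrophilic aromatic bromination; the free hydroxyl makes its own ring the most reactive, and in a polar solvent without amine base 1-naphthols are brominated mainly at the para position C4, while one equivalent of reagent limits dibromination.

Step 4
Reactants: 5 4-bromo-8-methoxynaphthalen-1-ol
Product: 6 4-bromo-8-methoxy-1-(methoxymethoxy)naphthalene
Conditions: NaH, MOMCl, DMF, 0 °C → rt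
Reagents that add atoms: chloromethyl methyl ether (MOMCl), COCCl
Why: MOM protection as in step 1; the aryl bromide is inert to NaH and to the alkylating agent.

Step 5
Reactants: 4 2-[8-methoxy-1-(methoxymethoxy)naphthalen-2-yl]-4,4,5,5-tetramethyl-1,3,2-dioxaborolane; 6 4-bromo-8-methoxy-1-(methoxymethoxy)naphthalene
Product: 7 8-methoxy-2-[5-methoxy-4-(methoxymethoxy)naphthalen-1-yl]-1-(methoxymethoxy)naphthalene
Conditions: Pd(OAc)2 (5 mol %), SPhos (10 mol %), K3PO4, toluene/H2O, 90 °C
Reagents that add atoms: none
Why: Suzuki–Miyaura coupling forms the A2–B4 bond; the dialkylbiarylphosphine ligand should make oxidative addition and transmetalation fast enough for an ortho-alkoxy boronate and a 1-naphthyl-type bromide to outrun protodeboronation, and MOM ethers are stable to aqueous base.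

Step 6
Reactants: 7 8-methoxy-2-[5-methoxy-4-(methoxymethoxy)naphthalen-1-yl]-1-(methoxymethoxy)naphthalene
Product: 9 8-methoxy-4-[8-methoxy-1-(methoxymethoxy)naphthalen-2-yl]-1-(methoxymethoxy)naphthalene-2-carbaldehyde, via 2-[3-lithio-5-methoxy-4-(methoxymethoxy)naphthalen-1-yl]-8-methoxy-1-(methoxymethoxy)naphthalene 8 (not isolated)
Conditions: n-BuLi, TMEDA, THF, −20 → 0 °C; DMF, −78 °C → rt; H2O
Reagents that add atoms: N,N-dimethylformamide (DMF), CN(C)C=O
Why: Directed ortho-metalation and formylation; B2 is the only C–H ortho to a MOM-oxy group in 7 (A2 is now arylated), so lithiation should give 8, and DMF delivers the aldehyde when the hemiaminal salt is hydrolysed.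

Step 7
Reactants: 10 2-bromo-6-methoxybenzaldehyde
Product: 11 1-(2-bromo-6-methoxyphenyl)prop-2-en-1-ol (racemic)
Conditions: vinylmagnesium bromide, THF, −78 → 0 °C; H2O
Reagents that add atoms: vinylmagnesium bromide, C=C[Mg]Br
Why: Grignard 1,2-addition to an aromatic aldehyde forms C1–C2 of unit C; the aryl bromide does not exchange with the vinyl Grignard reagent at low temperature, and the new stereocentre is formed racemic and erased in step 13.

Step 8
Reactants: 11 1-(2-bromo-6-methoxyphenyl)prop-2-en-1-ol
Product: 12 1-bromo-3-methoxy-2-[1-(methoxymethoxy)prop-2-en-1-yl]benzene (racemic)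
Conditions: MOMCl, iPr2NEt, CH2Cl2, 0 → 40 °C
Reagents that add atoms: chloromethyl methyl ether (MOMCl), COCCl
Why: MOM protection of a secondary alcohol under amine base, which leaves the allylic, benzylic proton alone; the ether carries no silicon that could migrate to the aryllithium of step 9 and ends as an aryl MOM ether after aromatization.

Step 9
Reactants: 12 1-bromo-3-methoxy-2-[1-(methoxymethoxy)prop-2-en-1-yl]benzene; 9 8-methoxy-4-[8-methoxy-1-(methoxymethoxy)naphthalen-2-yl]-1-(methoxymethoxy)naphthalene-2-carbaldehyde
Product: 14 {8-methoxy-4-[8-methoxy-1-(methoxymethoxy)naphthalen-2-yl]-1-(methoxymethoxy)naphthalen-2-yl}{3-methoxy-2-[1-(methoxymethoxy)prop-2-en-1-yl]phenyl}methanol (mixture of diastereomers), via [3-methoxy-2-[1-(methoxymethoxy)prop-2-en-1-yl]phenyl]lithium 13 (not isolated)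
Conditions: n-BuLi (1.0 equiv), THF, −78 °C; then 9, −78 → −20 °C; H2O
Reagents that add atoms: none
Why: Bromine–lithium exchange is faster than any deprotonation at −78 °C and the neighbouring MOM-oxy group chelates the aryllithium 13; its addition to aldehyde 9 forms C4–C4a, and the uncontrolled carbinol centre is removed in step 10.

Step 10
Reactants: 14 diaryl carbinol from step 9
Product: 15 {8-methoxy-4-[8-methoxy-1-(methoxymethoxy)naphthalen-2-yl]-1-(methoxymethoxy)naphthalen-2-yl}{3-methoxy-2-[1-(methoxymethoxy)prop-2-en-1-yl]phenyl}methanone (racemic)
Conditions: Dess–Martin periodinane, CH2Cl2, rt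
Reagents that add atoms: none
Why: Dess–Martin oxidation of a doubly benzylic secondary alcohol; the conditions are near neutral, so the MOM ethers, the vinyl group and the electron-rich naphthalenes should be untouched, and the diastereomers converge on one ketone.

Step 11
Reactants: 15 diaryl ketone from step 10
Product: 16 1-{8-methoxy-4-[8-methoxy-1-(methoxymethoxy)naphthalen-2-yl]-1-(methoxymethoxy)naphthalen-2-yl}-1-{3-methoxy-2-[1-(methoxymethoxy)prop-2-en-1-yl]phenyl}prop-2-en-1-ol (mixture of diastereomers)
Conditions: vinylmagnesium bromide (3 equiv), THF, −20 °C → rt; H2O; chromatography on Et3N-deactivated silica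
Reagents that add atoms: vinylmagnesium bromide, C=C[Mg]Br
Why: Grignard 1,2-addition to a non-enolizable diaryl ketone forms C4–C3; the reagent has no β-hydrogen for reduction and the ortho MOM-oxy group can chelate magnesium at the carbonyl; the tertiary centre forms without control and both diastereomers go forward.

Step 12
Reactants: 16 diene carbinol from step 11
Product: 17 5-methoxy-1-{8-methoxy-4-[8-methoxy-1-(methoxymethoxy)naphthalen-2-yl]-1-(methoxymethoxy)naphthalen-2-yl}-4-(methoxymethoxy)-1,4-dihydronaphthalen-1-ol (mixture of diastereomers; in unit numbering the C4 carbinol and the C1 MOM ether of unit C)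
Conditions: second-generation Grubbs catalyst RuCl2(H2IMes)(PCy3)(=CHPh) (5 mol %), CH2Cl2 (0.005 M), 40 °C
Reagents that add atoms: none
Why: Ring-closing olefin metathesis of an arene-tethered 1,7-diene, the known route from ortho-bis(alkenylmethyl)benzenes to 1,4-dihydronaphthalenes. The ruthenium carbene formed by loss of PCy3 engages the less hindered vinyl group on the secondary MOM-oxy carbon by (2+2) cycloaddition and cycloreversion, and the new alkylidene adds intramolecularly to the vinyl group on the tertiary carbinol; cycloreversion of that ruthenacyclobutane forms C2=C3, releases ethene and returns the propagating Ru=CH2 species. The one ring that closes is the six-membered future phenol ring of unit C, formed as the cis alkene that a six-membered ring demands, and the ortho carbons C4a and C8a of the arene hold the two chains within reach. No stereocentre is created; the two carbinol centres are untouched, either relative configuration fits a 1,4-dihydronaphthalene, so both diastereomers of 16 should close, and both centres are erased in step 13. The selectivity needed is closure over intermolecular metathesis and over double-bond migration: high dilution, the entropic advantage of a benzo-fused six-membered ring and two monosubstituted alkenes should secure the first, a moderate temperature and a short reaction time the second. The free tertiary hydroxyl is tolerated by the catalyst, and the medium is kept acid-free so that the carbinol does not ionize before the ring exists.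

Step 13
Reactants: 17 dihydronaphthalenol from step 12
Product: 19 8-methoxy-2-[4-hydroxy-3-(4-hydroxy-5-methoxynaphthalen-1-yl)-5-methoxynaphthalen-1-yl]naphthalen-1-ol (CNP0493720.0), via tris(methoxymethyl) ether 18 (not isolated)
Conditions: TsOH·H2O (10 mol %), CH2Cl2, 0 °C → rt; then MeOH, conc. HCl, 40 °C, under Ar
Reagents that add atoms: none
Why: E1 dehydration and aromatization: acid ionizes the tertiary, doubly benzylic and allylic C4 hydroxyl far more readily than the secondary C1 ether, and the delocalized cation loses the C1 proton to give naphthalene 18 with the oxygen kept on C1, peri to the methoxy group. Methanol is added only after aromatization, so it cannot be incorporated at C1 or C2, and methanolic HCl then cleaves the three aryl MOM acetals by acetal exchange.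

## Compound list

1 | 8-methoxynaphthalen-1-ol | COc1cccc2cccc(O)c12 | starting material
2 | 1-methoxy-8-(methoxymethoxy)naphthalene | COCOc1cccc2cccc(OC)c12 | intermediate
3 | 2-lithio-8-methoxy-1-(methoxymethoxy)naphthalene | COCOc1c([Li])ccc2cccc(OC)c12 | intermediate
4 | 2-[8-methoxy-1-(methoxymethoxy)naphthalen-2-yl]-4,4,5,5-tetramethyl-1,3,2-dioxaborolane | COCOc1c(B2OC(C)(C)C(C)(C)O2)ccc2cccc(OC)c12 | intermediate
5 | 4-bromo-8-methoxynaphthalen-1-ol | COc1cccc2c(Br)ccc(O)c12 | intermediate
6 | 4-bromo-8-methoxy-1-(methoxymethoxy)naphthalene | COCOc1ccc(Br)c2cccc(OC)c12 | intermediate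
7 | 8-methoxy-2-[5-methoxy-4-(methoxymethoxy)naphthalen-1-yl]-1-(methoxymethoxy)naphthalene (A2–B4 biaryl, bis-MOM ether) | COCOc1c(-c2ccc(OCOC)c3c(OC)cccc23)ccc2cccc(OC)c12 | intermediate
8 | 2-[3-lithio-5-methoxy-4-(methoxymethoxy)naphthalen-1-yl]-8-methoxy-1-(methoxymethoxy)naphthalene (7 lithiated at B2) | COCOc1c(-c2cc([Li])c(OCOC)c3c(OC)cccc23)ccc2cccc(OC)c12 | intermediate
9 | 8-methoxy-4-[8-methoxy-1-(methoxymethoxy)naphthalen-2-yl]-1-(methoxymethoxy)naphthalene-2-carbaldehyde | COCOc1c(-c2cc(C=O)c(OCOC)c3c(OC)cccc23)ccc2cccc(OC)c12 | intermediate
10 | 2-bromo-6-methoxybenzaldehyde | COc1cccc(Br)c1C=O | starting material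
11 | 1-(2-bromo-6-methoxyphenyl)prop-2-en-1-ol (racemic) | COc1cccc(Br)c1C(O)C=C | intermediate
12 | 1-bromo-3-methoxy-2-[1-(methoxymethoxy)prop-2-en-1-yl]benzene (racemic) | COCOC(C=C)c1c(Br)cccc1OC | intermediate
13 | [3-methoxy-2-[1-(methoxymethoxy)prop-2-en-1-yl]phenyl]lithium (racemic) | COCOC(C=C)c1c([Li])cccc1OC | intermediate
14 | {8-methoxy-4-[8-methoxy-1-(methoxymethoxy)naphthalen-2-yl]-1-(methoxymethoxy)naphthalen-2-yl}{3-methoxy-2-[1-(methoxymethoxy)prop-2-en-1-yl]phenyl}methanol (mixture of diastereomers) | COc1cccc(C(O)c2cc(-c3ccc4cccc(OC)c4c3OCOC)c3cccc(OC)c3c2OCOC)c1C(OCOC)C=C | intermediate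
15 | {8-methoxy-4-[8-methoxy-1-(methoxymethoxy)naphthalen-2-yl]-1-(methoxymethoxy)naphthalen-2-yl}{3-methoxy-2-[1-(methoxymethoxy)prop-2-en-1-yl]phenyl}methanone (racemic) | COc1cccc(C(=O)c2cc(-c3ccc4cccc(OC)c4c3OCOC)c3cccc(OC)c3c2OCOC)c1C(OCOC)C=C | intermediate
16 | 1-{8-methoxy-4-[8-methoxy-1-(methoxymethoxy)naphthalen-2-yl]-1-(methoxymethoxy)naphthalen-2-yl}-1-{3-methoxy-2-[1-(methoxymethoxy)prop-2-en-1-yl]phenyl}prop-2-en-1-ol (mixture of diastereomers) | COc1cccc(C(O)(C=C)c2cc(-c3ccc4cccc(OC)c4c3OCOC)c3cccc(OC)c3c2OCOC)c1C(OCOC)C=C | intermediate
17 | 5-methoxy-1-{8-methoxy-4-[8-methoxy-1-(methoxymethoxy)naphthalen-2-yl]-1-(methoxymethoxy)naphthalen-2-yl}-4-(methoxymethoxy)-1,4-dihydronaphthalen-1-ol (mixture of diastereomers) | COc1cccc2c1C(OCOC)C=CC2(O)c1cc(-c3ccc4cccc(OC)c4c3OCOC)c3cccc(OC)c3c1OCOC | intermediate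
18 | 8-methoxy-2-{5-methoxy-3-[5-methoxy-4-(methoxymethoxy)naphthalen-1-yl]-4-(methoxymethoxy)naphthalen-1-yl}-1-(methoxymethoxy)naphthalene (tris-MOM ether of the target) | COCOc1c(-c2cc(-c3ccc(OCOC)c4c(OC)cccc34)c(OCOC)c3c(OC)cccc23)ccc2cccc(OC)c12 | intermediate
19 | 8-methoxy-2-[4-hydroxy-3-(4-hydroxy-5-methoxynaphthalen-1-yl)-5-methoxynaphthalen-1-yl]naphthalen-1-ol (CNP0493720.0) | COc1cccc2ccc(-c3cc(-c4ccc(O)c5c(OC)cccc45)c(O)c4c(OC)cccc34)c(O)c12 | target

## Step count and risks

Total: 13 steps. Longest linear sequence: 9 steps (steps 1, 2, 5, 6, 9, 10, 11, 12, 13, from naphthol 1).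

**Step 12 (key step).** The second alkene sits on a carbon that bears two aryl groups and a hydroxyl, so turnover may be slow. A slow catalyst decays to ruthenium hydrides that move the allylic double bond into conjugation with the ether oxygen, and the accessible vinyl group may meanwhile dimerize by intermolecular metathesis. Fallback: give up the ring synthesis for unit C and make the B2–C4 bond by cross-coupling. This sets out from biaryl 7: lithiation as in step 6 (via 8) and trapping with iPrOBpin would give 2-{8-methoxy-4-[8-methoxy-1-(methoxymethoxy)naphthalen-2-yl]-1-(methoxymethoxy)naphthalen-2-yl}-4,4,5,5-tetramethyl-1,3,2-dioxaborolane F1. Suzuki coupling of F1 with bromide 6 under the conditions of step 5 would return to the route at 18, which then needs only the methanolic HCl stage of step 13.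

**Step 13.** Two things can go wrong. MOM ethers may be cleaved before aromatization is complete, and the methoxymethyl cation set free may then alkylate the liberated naphthols at their open positions (A4, C2). The free trinaphthol may also be oxidized by air during work-up. Fallback: separate the two events and change the cleavage from protic solvolysis to transfer of the acetal carbon to sulfur. This sets out from 18, isolated after the TsOH stage; ZnBr2 and propane-1-thiol in CH2Cl2 at 0 °C under argon should remove the MOM groups while the thiol captures the electrophile, returning to the route at 19. No new compound is involved.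

**Step 3.** Bromination ortho to the hydroxyl (C2) and double bromination may compete with para substitution, and the isomers may be hard to separate. Fallback: use the over-reaction. This sets out from 1: two equivalents of NBS should give 2,4-dibromo-8-methoxynaphthalen-1-ol F2, and MOM protection as in step 4 gives 2,4-dibromo-8-methoxy-1-(methoxymethoxy)naphthalene F3. Selective bromine–metal exchange at C2, which the neighbouring MOM-oxy group assists (n-BuLi, THF, −100 °C, or iPrMgCl·LiCl), followed by protonation, returns to the route at 6.

**Step 6.** Lithiation may be incomplete or may occur at other sites, namely the positions ortho to the methoxy groups or the hydrogens of unit B that lie near the MOM-oxy group of unit A. The result would be a mixture of formylated biaryls. Fallback: place the formyl group before the biaryl bond is made. This sets out from 1 by way of F2 and F3 as described under step 3: the same selective exchange at C2 of F3, quenched with DMF, would give 4-bromo-8-methoxy-1-(methoxymethoxy)naphthalene-2-carbaldehyde F4. Suzuki coupling of F4 with boronate 4 under the conditions of step 5 returns to the route at 9.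

**Step 11.** 1,2-Addition to a carbonyl flanked by two ortho-substituted aryl groups may be slow. The Grignard reagent may then instead displace the chelating MOM-oxy group at B1 by addition–elimination on the naphthalene ring. Fallback: use a slimmer, linear nucleophile and adjust the oxidation level afterwards. This sets out from 15: lithium (trimethylsilyl)acetylide in THF at −78 °C would give 1-{8-methoxy-4-[8-methoxy-1-(methoxymethoxy)naphthalen-2-yl]-1-(methoxymethoxy)naphthalen-2-yl}-1-{3-methoxy-2-[1-(methoxymethoxy)prop-2-en-1-yl]phenyl}-3-(trimethylsilyl)prop-2-yn-1-ol F5. K2CO3 in methanol would give the terminal alkyne 1-{8-methoxy-4-[8-methoxy-1-(methoxymethoxy)naphthalen-2-yl]-1-(methoxymethoxy)naphthalen-2-yl}-1-{3-methoxy-2-[1-(methoxymethoxy)prop-2-en-1-yl]phenyl}prop-2-yn-1-ol F6. Semi-hydrogenation of F6 (H2, Pd/CaCO3 poisoned with Pb(OAc)2, quinoline), stopped at one equivalent, returns to the route at 16.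

## Further compounds

F1 | step 12 | 2-{8-methoxy-4-[8-methoxy-1-(methoxymethoxy)naphthalen-2-yl]-1-(methoxymethoxy)naphthalen-2-yl}-4,4,5,5-tetramethyl-1,3,2-dioxaborolane | COCOc1c(-c2cc(B3OC(C)(C)C(C)(C)O3)c(OCOC)c3c(OC)cccc23)ccc2cccc(OC)c12
F0 | step 13 | none | none
F2 | step 3 | 2,4-dibromo-8-methoxynaphthalen-1-ol | COc1cccc2c(Br)cc(Br)c(O)c12
F3 | step 3 | 2,4-dibromo-8-methoxy-1-(methoxymethoxy)naphthalene | COCOc1c(Br)cc(Br)c2cccc(OC)c12
F4 | step 6 | 4-bromo-8-methoxy-1-(methoxymethoxy)naphthalene-2-carbaldehyde | COCOc1c(C=O)cc(Br)c2cccc(OC)c12
F5 | step 11 | 1-{8-methoxy-4-[8-methoxy-1-(methoxymethoxy)naphthalen-2-yl]-1-(methoxymethoxy)naphthalen-2-yl}-1-{3-methoxy-2-[1-(methoxymethoxy)prop-2-en-1-yl]phenyl}-3-(trimethylsilyl)prop-2-yn-1-ol (mixture of diastereomers) | COc1cccc(C(O)(C#C[Si](C)(C)C)c2cc(-c3ccc4cccc(OC)c4c3OCOC)c3cccc(OC)c3c2OCOC)c1C(OCOC)C=C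
F6 | step 11 | 1-{8-methoxy-4-[8-methoxy-1-(methoxymethoxy)naphthalen-2-yl]-1-(methoxymethoxy)naphthalen-2-yl}-1-{3-methoxy-2-[1-(methoxymethoxy)prop-2-en-1-yl]phenyl}prop-2-yn-1-ol (mixture of diastereomers) | COc1cccc(C(O)(C#C)c2cc(-c3ccc4cccc(OC)c4c3OCOC)c3cccc(OC)c3c2OCOC)c1C(OCOC)C=C
A1 | alternative 1 | tris(methoxymethyl) ether of the target (identical with 18) | COCOc1c(-c2cc(-c3ccc(OCOC)c4c(OC)cccc34)c(OCOC)c3c(OC)cccc23)ccc2cccc(OC)c12
A2 | alternative 1 | 4-{5-methoxy-3-[5-methoxy-4-(methoxymethoxy)naphthalen-1-yl]-4-(methoxymethoxy)naphthalen-1-yl}-3-(methoxymethoxy)-2-(trimethylsilyl)phenyl trifluoromethanesulfonate | COCOc1c(-c2cc(-c3ccc(OCOC)c4c(OC)cccc34)c(OCOC)c3c(OC)cccc23)ccc(OS(=O)(=O)C(F)(F)F)c1[Si](C)(C)C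
A3 | alternative 1 | 3-methoxy-2H-pyran-2-one | COc1cccoc1=O
A4 | alternative 2 | 8-methoxy-2-{5-methoxy-3-[5-methoxy-4-(methoxymethoxy)naphthalen-1-yl]-4-(methoxymethoxy)naphthalen-1-yl}naphthalen-1-ol | COc1cccc2ccc(-c3cc(-c4ccc(OCOC)c5c(OC)cccc45)c(OCOC)c4c(OC)cccc34)c(O)c12
A5 | alternative 2 | N,N-diethyl-2-methoxy-6-[(E)-3-{5-methoxy-3-[5-methoxy-4-(methoxymethoxy)naphthalen-1-yl]-4-(methoxymethoxy)naphthalen-1-yl}prop-2-en-1-yl]benzamide | CCN(CC)C(=O)c1c(OC)cccc1C/C=C/c1cc(-c2ccc(OCOC)c3c(OC)cccc23)c(OCOC)c2c(OC)cccc12
A6 | alternative 3 | 8-methoxy-4-{8-methoxy-4-[8-methoxy-1-(methoxymethoxy)naphthalen-2-yl]-1-(methoxymethoxy)naphthalen-2-yl}naphthalen-1-ol | COc1cccc2c(-c3cc(-c4ccc5cccc(OC)c5c4OCOC)c4cccc(OC)c4c3OCOC)ccc(O)c12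
A7 | alternative 3 | 2-iodo-3-methoxyphenyl trifluoromethanesulfonate | COc1cccc(OS(=O)(=O)C(F)(F)F)c1I
A8 | alternative 3 | (E)-4-{8-methoxy-4-[8-methoxy-1-(methoxymethoxy)naphthalen-2-yl]-1-(methoxymethoxy)naphthalen-2-yl}-1,1-bis(trimethylsilyloxy)buta-1,3-diene | C[Si](C)(C)OC(O[Si](C)(C)C)=C/C=C/c1cc(-c2ccc3cccc(OC)c3c2OCOC)c2cccc(OC)c2c1OCOC
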